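# Celastolide: proposed total synthesis

**Retrosynthetic overview**
1. Celastolide ⇐ its C29 methyl ester ⇐ cyclic enol ether **20** plus a propionate unit. Radical carbolactonization closes the γ‑lactone/acylal last and sets C5, C4 and C24.
2. **20** ⇐ tertiary alcohol **19** in one cationic cascade (C14 cation → C8=C9 alkene → dihydropyran C10=C5 alkene). This forms rings C and B with Me‑26 and Me‑25 syn‑diaxial, and **19** ⇐ cross‑metathesis of **15** with **18**.
3. **15** ⇐ cis‑D/E ketone **11**. Ring D comes from a Robinson annulation on ring‑E ketone **7** (Michael sets C17), C18 from hydrogenation, and C13 from a second Michael addition.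
4. **7** ⇐ hydroboration/oxidation of the organocatalytic Diels–Alder adduct of isoprene and methacrolein (sets C20). Ring order: E, D, then C and B together, then the lactone.

Assumption: celastolide is the 2,3‑seco‑friedelane acylal exactly as drawn (free 29‑COOH, exo 4‑Me). The acid is carried as its methyl ester and C4 is equilibrated to the exo epimer.

## Route

**Step 1**
Reactants: 1 isoprene; 2 methacrolein
Product: 3 (R)‑1,4‑dimethylcyclohex‑3‑ene‑1‑carbaldehyde
Conditions: chiral imidazolidinone·HClO4 (20 mol %), MeCN/H2O, –20 °C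
Reagents that add atoms: none
Why: Iminium‑ion Diels–Alder; the "para" adduct places quaternary C(Me)(CHO) 1,4 to the ring methyl, and the iminium face selectivity sets C20, the first stereocenter (catalyst enantiomer chosen to give R).

**Step 2**
Reactants: 3
Product: 4 (R)‑1,4‑dimethylcyclohex‑3‑ene‑1‑carboxylic acid
Conditions: NaClO2, NaH2PO4, 2‑methyl‑2‑butene, t‑BuOH/H2O, 25 °C
Reagents that add atoms: sodium chlorite, [Na+].[O-]Cl=O
Why: Pinnick oxidation of the non‑enolizable aldehyde; the alkene survives because the scavenger removes HOCl, and C20 is untouched.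

**Step 3**
Reactants: 4
Product: 5 methyl (R)‑1,4‑dimethylcyclohex‑3‑ene‑1‑carboxylate
Conditions: MeI, K2CO3, DMF, 25 °C
Reagents that add atoms: iodomethane, CI
Why: Carboxylate SN2 methylation gives the ester that will become C29.

**Step 4**
Reactants: 5
Product: 6 methyl (1R)‑3‑hydroxy‑1,4‑dimethylcyclohexane‑1‑carboxylate (diastereomer mixture at C3/C4)
Conditions: 9‑BBN, THF, 25→60 °C; then NaBO3·4H2O, THF/H2O
Reagents that add atoms: hydrogen peroxide (from perborate), OO
Why: Hydroboration–oxidation is anti‑Markovnikov and puts oxygen on the secondary carbon (C18); the new C17/C18 stereocenters are erased in the next step.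

**Step 5**
Reactants: 6
Product: 7 methyl (1R)‑1,4‑dimethyl‑3‑oxocyclohexane‑1‑carboxylate (C4 epimerizable)
Conditions: Dess–Martin periodinane, NaHCO3, CH2Cl2, 25 °C
Reagents that add atoms: none
Why: Alcohol oxidation gives the 2‑methylcyclohexanone that is the Robinson donor; C17 is an epimerizable stereocenter.

**Step 6**
Reactants: 7; 8 pent‑1‑en‑3‑one (EVK)
Product: 9 methyl (1R,4R)‑1,4‑dimethyl‑3‑oxo‑4‑(3‑oxopentyl)cyclohexane‑1‑carboxylate (chain cis to CO2Me)
Conditions: 9‑amino‑9‑deoxy‑epi‑quinine or ‑epi‑quinidine (20 mol %; pseudoenantiomer chosen to give R at C17), TFA (40 mol %), toluene, 25 °C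
Reagents that add atoms: none
Why: Primary‑amine enamine catalysis of α‑branched ketones attacks through the more substituted enamine, and the catalyst's facial control creates quaternary C17 with C16 α and Me‑28 β (Michael step of the Robinson annulation).

**Step 7**
Reactants: 9
Product: 10 D/E‑bicyclic enone (O=C14–C13(Me‑27)=C18; 17β‑Me, 20β‑Me, 20α‑CO2Me)
Conditions: pyrrolidine, AcOH, toluene, 80 °C
Reagents that add atoms: none
Why: Intramolecular aldol condensation of the ethyl‑ketone α'‑CH2 (C13) onto the C18 ketone closes ring D; no new sp3 stereocenter arises.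

**Step 8**
Reactants: 10
Product: 11 cis‑fused saturated ketone (18β‑H, 17β‑Me; C13 epimeric)
Conditions: H2 (5 atm), 10 % Pd/C, KOH, MeOH, 25 °C
Reagents that add atoms: none
Why: Hydrogenation of angular‑methyl enones under basic conditions gives cis ring fusion, so H‑18 is delivered syn to Me‑28; C13 is an epimerizable α‑carbon and is set later.

**Step 9**
Reactants: 11; 12 methyl vinyl ketone
Product: 13 ketone with C13 quaternary: Me‑27 α, chain CH2CH2C(=O)CH3 (C12, C11, C9, C25) β
Conditions: 9‑amino‑9‑deoxy‑epi‑quinine or ‑epi‑quinidine (20 mol %; pseudoenantiomer chosen for S at C13), TFA (40 mol %), toluene, 25 °C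
Reagents that add atoms: none
Why: Enamine‑catalysed Michael addition at the more substituted α‑carbon C13 builds the quaternary center; catalyst control delivers the chain to the β face so that Me‑27 is α. The methyl ketone carbon is C9 and its CH3 is C25.

**Step 10**
Reactants: 13
Product: 14 alkene‑ketone, C9(=CH2)CH3 chain, C14 ketone retained
Conditions: Ph3PCH3Br, KOtBu, THF, 0 °C
Reagents that add atoms: methylenetriphenylphosphorane, C=P(c1ccccc1)(c1ccccc1)c1ccccc1
Why: Wittig methylenation is selective for the unhindered methyl ketone over the neopentylic ring ketone and gives the 1,1‑disubstituted alkene needed for metathesis.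

**Step 11**
Reactants: 14
Product: 15 tertiary alcohol (C14–OH, Me‑26; C14 epimers)
Conditions: MeLi, CeCl3, THF, –78 °C
Reagents that add atoms: methyllithium, C[Li]
Why: Organocerium 1,2‑addition to the hindered ketone installs Me‑26 as the cation precursor; both C14 epimers ionize to the same cation, so C14 configuration is irrelevant.

**Step 12**
Reactants: 16 tetrahydro‑2H‑pyran‑3‑one
Product: 17 5,6‑dihydro‑2H‑pyran‑3‑yl triflate
Conditions: KHMDS, THF, –78 °C; then PhNTf2
Reagents that add atoms: N‑phenylbis(trifluoromethanesulfonimide), FC(F)(F)S(=O)(=O)N(c1ccccc1)S(=O)(=O)C(F)(F)F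
Why: Kinetic enolization toward C4 followed by triflation gives the C3=C4 enol triflate, which becomes the future C5=C10 alkene and oxane ring.

**Step 13**
Reactants: 17
Product: 18 3‑(but‑3‑en‑1‑yl)‑5,6‑dihydro‑2H‑pyran
Conditions: but‑3‑enylZnBr, Pd(PPh3)4 (5 mol %), THF, 50 °C
Reagents that add atoms: but‑3‑en‑1‑ylzinc bromide, C=CCC[Zn]Br
Why: Negishi coupling of a vinyl triflate attaches C6–C7–C8(=CH2) to C5 and leaves the ring alkene and terminal alkene intact.

**Step 14**
Reactants: 15; 18 (3 equiv)
Product: 19 cascade substrate, (E)‑C9=C8 trisubstituted alkene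
Conditions: Hoveyda–Grubbs II (5 mol %), CH2Cl2, 40 °C, ethylene purge
Reagents that add atoms: none
Why: Cross‑metathesis of the 1,1‑disubstituted alkene of 15 with the terminal alkene of 18 forms the thermodynamically favoured (E)‑trisubstituted C9=C8 bond (C11 trans to C7).

**Step 15**
Reactants: 19
Product: 20 pentacyclic enol ether (rings B, C, D, E and the oxane ring; C5=C24)
Conditions: SnCl4 (2 equiv), CH2Cl2, –78 → –30 °C; then Et3N, –78 °C
Reagents that add atoms: none
Why: Proposed new method: ionization gives the C14 tertiary cation, whose trans‑diequatorial capture by C8 of the (E)‑alkene (6‑endo, chair) gives the C9 cation with Me‑25 syn‑diaxial to Me‑26. The endocyclic dihydropyran alkene then closes ring B through C10 (6‑endo, H‑10 α), and the C5 cation takes a 1,2‑hydride shift from the O–CH2 (C24) to an oxocarbenium that Et3N converts to the enol ether. This is a Johnson/Corey cation–olefin polycyclization with Prins‑type hydride‑shift termination, here on the friedelane Me‑9/Me‑14/Me‑13 pattern with a cyclic oxa‑terminator; the preset C13 (Me α) fixes C14 (Me β), C8 (H α), C9 (Me β) and C10 (H α).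

**Step 16**
Reactants: 20
Product: 21 celastolide methyl ester
Conditions: methyl 2‑bromopropanoate (3 equiv), fac‑Ir(ppy)3 (1 mol %), 2,6‑lutidine, MeCN, blue LEDs, 25 °C; then DBU, PhMe, 50 °C
Reagents that add atoms: methyl 2‑bromopropanoate, CC(Br)C(=O)OC
Why: Photoredox radical carbolactonization (Heiba–Dessau‑type γ‑lactone synthesis). The electrophilic α‑ester radical adds to nucleophilic C5 from the α face (β face shielded by Me‑25), the C24 α‑oxy radical is oxidised to the oxocarbenium, and the ester carbonyl traps it cis on the oxane ring with loss of MeBr, which fixes C24 relative to C5; DBU equilibrates C4 to the exo‑methyl epimer.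

**Step 17**
Reactants: 21
Product: 22 celastolide
Conditions: Me3SnOH, 1,2‑dichloroethane, 80 °C
Reagents that add atoms: trimethyltin hydroxide, C[Sn](C)(C)O
Why: Sn‑mediated neutral ester hydrolysis cleaves the hindered 20α‑methyl ester without disturbing the acylal or the stereocenters.

## Compound list

1 | isoprene | C=CC(C)=C | starting material
2 | methacrolein | C=C(C)C=O | starting material
3 | (R)‑1,4‑dimethylcyclohex‑3‑ene‑1‑carbaldehyde | O=C[C@@]1(C)CC=C(C)CC1 | intermediate
4 | (R)‑1,4‑dimethylcyclohex‑3‑ene‑1‑carboxylic acid | OC(=O)[C@@]1(C)CC=C(C)CC1 | intermediate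
5 | methyl (R)‑1,4‑dimethylcyclohex‑3‑ene‑1‑carboxylate | COC(=O)[C@@]1(C)CC=C(C)CC1 | intermediate
6 | methyl (1R)‑3‑hydroxy‑1,4‑dimethylcyclohexane‑1‑carboxylate (C3/C4 mixture) | COC(=O)[C@@]1(C)CC(O)C(C)CC1 | intermediate
7 | methyl (1R)‑1,4‑dimethyl‑3‑oxocyclohexane‑1‑carboxylate | COC(=O)[C@@]1(C)CC(=O)C(C)CC1 | intermediate
8 | pent‑1‑en‑3‑one | C=CC(=O)CC | starting material
9 | methyl (1R,4R)‑1,4‑dimethyl‑3‑oxo‑4‑(3‑oxopentyl)cyclohexane‑1‑carboxylate | COC(=O)[C@@]1(C)CC(=O)[C@@](C)(CCC(=O)CC)CC1 | intermediate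
10 | D/E bicyclic enone (C14=O, C13(Me)=C18, 17β‑Me, 20β‑Me/20α‑CO2Me) | COC(=O)[C@@]1(C)CC2=C(C)C(=O)CC[C@@]2(C)CC1 | intermediate
11 | cis‑D/E ketone (18β‑H, 17β‑Me; C13 unassigned) | COC(=O)[C@@]1(C)C[C@H]2C(C)C(=O)CC[C@@]2(C)CC1 | intermediate
12 | methyl vinyl ketone | C=CC(C)=O | starting material
13 | C13‑quaternary 1,5‑diketone (13α‑Me, 13β‑CH2CH2COCH3) | COC(=O)[C@@]1(C)C[C@H]2[C@](C)(CCC(C)=O)C(=O)CC[C@@]2(C)CC1 | intermediate
14 | isopropenyl‑chain ketone | COC(=O)[C@@]1(C)C[C@H]2[C@](C)(CCC(C)=C)C(=O)CC[C@@]2(C)CC1 | intermediate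
15 | C14 tertiary alcohol (C14 epimers) | COC(=O)[C@@]1(C)C[C@H]2[C@](C)(CCC(C)=C)C(C)(O)CC[C@@]2(C)CC1 | intermediate
16 | tetrahydro‑2H‑pyran‑3‑one | O=C1CCCOC1 | starting material
17 | 5,6‑dihydro‑2H‑pyran‑3‑yl triflate | FC(F)(F)S(=O)(=O)OC1=CCCOC1 | intermediate
18 | 3‑(but‑3‑en‑1‑yl)‑5,6‑dihydro‑2H‑pyran | C=CCCC1=CCCOC1 | intermediate
19 | cascade substrate, (E)‑C9=C8 | COC(=O)[C@@]1(C)C[C@H]2[C@](C)(CC/C(C)=C/CCC3=CCCOC3)C(C)(O)CC[C@@]2(C)CC1 | intermediate
20 | pentacyclic C5=C24 enol ether | O1CC[C@H]3[C@]4(C)CC[C@@]5(C)[C@@H]6C[C@](C)(C(=O)OC)CC[C@]6(C)CC[C@]5(C)[C@H]4CCC3=C1 | intermediate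
21 | celastolide methyl ester | C[C@H]1C(=O)O[C@@H]2OCC[C@H]3[C@]4(C)CC[C@@]5(C)[C@@H]6C[C@](C)(C(=O)OC)CC[C@]6(C)CC[C@]5(C)[C@H]4CC[C@]213 | intermediate
22 | celastolide | C[C@H]1C(=O)O[C@@H]2OCC[C@H]3[C@]4(C)CC[C@@]5(C)[C@@H]6C[C@](C)(C(=O)O)CC[C@]6(C)CC[C@]5(C)[C@H]4CC[C@]213 | target

**Total steps:** 17. **Longest linear sequence:** 15 (steps 1–11, then 14–17).

**Three steps most likely to fail**
1. **Step 15 (proposed new cascade).** The C14 cation could undergo a 1,2‑Me shift or E1 loss of H‑10 instead of the cascade. Fallback (known chemistry): dehydrate 19 to the Δ14‑alkene, epoxidize, and run the Cp2TiCl radical epoxypolyene cyclization (Cuerva–Oltra), then remove the C15–OH (Barton–McCombie).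
2. **Step 16.** Radical addition to the hindered C5 may be slow. Fallback: Rh2(OAc)4 cyclopropanation of 20 with methyl 2‑diazopropanoate, then Lewis‑acid donor–acceptor cyclopropane ring‑opening and lactonization.
3. **Step 9.** Forming the quaternary C13 next to the cis ring fusion by amine catalysis may be sluggish or unselective. Fallback: thermodynamic enolate alkylation of 11 (KOtBu) with 4‑iodo‑2‑methylbut‑1‑ene, separating the C13 epimers, which gives 14 directly and skips steps 9–10.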